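**Plan**
1. Numbering: each half is a tetralin (C1 CH-CH3, C2, C3, C4 CH-isopropyl, C4a, C5, C6 C-CH3, C7 C-OH, C8 biaryl carbon, C8a); primes mark the second half.
2. Retrosynthetic cuts, in order: the two O–CH3 bonds; the ring bonds C4–C4a and C4'–C4a' (through C3=C4 alkenes); the four isopropyl C–CH3 bonds; C8a–C1 and C8a'–C1'; last C8–C8'.
3. Enabling feature: before ring closure, CH3–C1–C2–C3–C4–C(isopropyl methine) is an unbranched six-carbon chain joined to the arene only at C8a. It is sorbic acid, with the δ-carbon as C1 and the carboxyl carbon as the isopropyl methine.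
4. Forward order: biaryl bond first (Ullmann), axis resolved, both chains attached at once by iridium-catalysed 1,6-arylation of ethyl sorbate (no ring formed), then both cyclohexene rings closed together by cyclodehydration of isopropyl ketones made from the esters.
5. Stereochemistry: C1/C1' (S) from the chiral diene ligand on iridium; C4/C4' (S) from hydrogenation of C3=C4 anti to the pseudoaxial C1 methyl (cis); the axis from resolution of the dibromobiaryl.

Key step: step 5

Remark 1: the target formula fixes (1S,4S,1'S,4'S) but not the sense of the tetra-ortho-substituted axis; the route is written for the (aS) atropisomer (the other enantiomer of 5 would give the (aR) series), and the SMILES strings carry no axial descriptor.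
Remark 2: the (S,S)-enantiomer of the diene ligand is assumed to direct the aryl group to the face of the δ-carbon that gives (S) at C1; if the sense is the reverse, the (R,R)-ligand is used in the same step.

**Step 1**
Reactants: 1 5-bromo-2-methylanisole
Product: 3 1-bromo-2-iodo-3-methoxy-4-methylbenzene, via aryllithium 2 (not isolated)
Conditions: LDA, THF, −78 °C; then I2, −78 °C to rt
Reagents that add atoms: iodine, II
Why: Directed ortho-metalation: the ring hydrogen flanked by OMe and Br is the most acidic, LDA removes it at −78 °C before LiBr can be lost to an aryne, and iodine traps the aryllithium at the future C8.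

**Step 2**
Reactants: 3 1-bromo-2-iodo-3-methoxy-4-methylbenzene (two molecules)
Product: 4 rac-6,6'-dibromo-2,2'-dimethoxy-3,3'-dimethylbiphenyl
Conditions: Cu powder (activated), DMF, 150 °C
Reagents that add atoms: none
Why: Ullmann homocoupling: copper inserts into C–I much faster than into C–Br, so C8–C8' forms between the iodinated carbons and both bromides survive, as known for 2-iodo-3-bromoanisoles.

**Step 3**
Reactants: 4 rac-6,6'-dibromo-2,2'-dimethoxy-3,3'-dimethylbiphenyl
Product: 5 (aS)-6,6'-dibromo-2,2'-dimethoxy-3,3'-dimethylbiphenyl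
Conditions: preparative HPLC, amylose tris(3,5-dimethylphenylcarbamate) phase, hexane/i-PrOH
Reagents that add atoms: none
Why: Chromatographic resolution of atropisomers: four ortho substituents make the axis configurationally stable, so the enantiomers separate on a polysaccharide chiral phase, and the sense of the axis is assigned by anomalous-dispersion X-ray analysis using the bromine atoms.

**Step 4**
Reactants: 5 (aS)-6,6'-dibromo-2,2'-dimethoxy-3,3'-dimethylbiphenyl; 6 trimethyl borate
Product: 9 (aS)-(2,2'-dimethoxy-3,3'-dimethylbiphenyl-6,6'-diyl)diboronic acid, via dilithiobiaryl 7 (not isolated), via bis(dimethyl boronate) 8 (not isolated)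
Conditions: n-BuLi (2.2 equiv), THF, −78 °C; cannulated into B(OMe)3 (6 equiv), THF, −78 °C to rt; 1 M HCl
Reagents that add atoms: trimethyl borate (6), COB(OC)OC; water, O
Why: Bromine–lithium exchange followed by electrophilic borylation: both bromides exchange at −78 °C, inverse addition to excess borate lets each carbanion meet its own boron (suppressing a bridged diarylborinate), and acid hydrolysis frees the diboronic acid with the axis untouched.

**Step 5**
Reactants: 9 (aS)-(2,2'-dimethoxy-3,3'-dimethylbiphenyl-6,6'-diyl)diboronic acid; 10 ethyl sorbate (6 equiv)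
Product: 11 diethyl (3Z,3'Z,5S,5'S)-5,5'-[(aS)-2,2'-dimethoxy-3,3'-dimethylbiphenyl-6,6'-diyl]bis(hex-3-enoate)
Conditions: [IrCl((S,S)-Me-tfb*)]2 (5 mol%, preformed from [IrCl(coe)2]2 and the C2-symmetric dimethyl-tetrafluorobenzobarrelene diene Me-tfb*), K2CO3, toluene/H2O, 60 °C
Reagents that add atoms: ethyl sorbate (10), C/C=C/C=C/C(=O)OCC
Why: Hydroxide-assisted transmetalation of each B(OH)2 group to monovalent iridium gives an aryl–iridium species that binds ethyl sorbate as an s-cis η4-diene; the aryl group migrates to the δ-carbon, and protonation of the resulting π-allyl/oxa-π-allyl iridium at the α-carbon releases the (Z)-β,γ-unsaturated ester and regenerates Ir–OH, once at each boron. The closest known reaction type is the iridium/chiral-diene-catalysed enantioselective 1,6-addition of arylboronic acids or boroxines to δ-substituted 2,4-dienoates and dienones. No ring is closed; the two skeletal bonds C8a–C1 and C8a'–C1' are made. Both new stereocentres (C1, C1') are set by the chiral diene, which exposes one enantioface of the coordinated δ-carbon to the migrating aryl group; because the two additions are independent, a wrongly set centre ends up in a diastereomer that chromatography should remove. The step needs 1,6- over 1,4-regioselectivity, which η4-coordination of the diene to iridium secures, and arylation faster than protodeboronation, which is helped by excess sorbate and by each boron-bearing C8a having only one ortho substituent (the other ring) while C4a is still C–H.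

**Step 6**
Reactants: 11 diethyl (3Z,3'Z,5S,5'S)-5,5'-[(aS)-2,2'-dimethoxy-3,3'-dimethylbiphenyl-6,6'-diyl]bis(hex-3-enoate)
Product: 12 diethyl (5S,5'S)-5,5'-[(aS)-2,2'-dimethoxy-3,3'-dimethylbiphenyl-6,6'-diyl]dihexanoate
Conditions: H2 (1 atm), 5% Pt/C, EtOAc, rt
Reagents that add atoms: none
Why: Heterogeneous hydrogenation: platinum reduces the cis-disubstituted alkenes with little double-bond migration, so the allylic, benzylic C1–H is not drawn into conjugation and the stereocentres persist, while any α,β-isomer formed in step 5 converges on the same diester.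

**Step 7**
Reactants: 12 diethyl (5S,5'S)-5,5'-[(aS)-2,2'-dimethoxy-3,3'-dimethylbiphenyl-6,6'-diyl]dihexanoate
Product: 14 diethyl (5S,5'S)-5,5'-[(aS)-2,2'-dimethoxy-3,3'-dimethylbiphenyl-6,6'-diyl]bis(2-hydroxyhexanoate) (both C2 epimers), via dipotassium bis-enolate 13 (not isolated)
Conditions: KHMDS (2.6 equiv), THF, −78 °C; 2-(phenylsulfonyl)-3-phenyloxaziridine (3 equiv), −78 °C; aq. NH4Cl
Reagents that add atoms: 2-(phenylsulfonyl)-3-phenyloxaziridine, O=S(=O)(c1ccccc1)N1OC1c1ccccc1
Why: Enolate oxidation with an N-sulfonyloxaziridine: each ester becomes its potassium enolate and electrophilic oxygen is transferred to the α-carbon (future C4); the new carbinol centres form without control and are erased in step 9.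

**Step 8**
Reactants: 14 diethyl (5S,5'S)-5,5'-[(aS)-2,2'-dimethoxy-3,3'-dimethylbiphenyl-6,6'-diyl]bis(2-hydroxyhexanoate)
Product: 15 (6S,6'S)-6,6'-[(aS)-2,2'-dimethoxy-3,3'-dimethylbiphenyl-6,6'-diyl]bis(2-methylheptane-2,3-diol) (both C3 epimers)
Conditions: MeMgBr (8 equiv), THF, 0 °C to rt; aq. NH4Cl
Reagents that add atoms: methylmagnesium bromide, C[Mg]Br
Why: Grignard addition: after deprotonation of the hydroxyl groups, MeMgBr adds twice to each ester carbonyl, turning the former carboxyl carbon into the C(OH)Me2 carbon that becomes the isopropyl methine.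

**Step 9**
Reactants: 15 (6S,6'S)-6,6'-[(aS)-2,2'-dimethoxy-3,3'-dimethylbiphenyl-6,6'-diyl]bis(2-methylheptane-2,3-diol)
Product: 17 (aS,1S,1'S)-4,4'-diisopropyl-7,7'-dimethoxy-1,1',6,6'-tetramethyl-1,1',2,2'-tetrahydro-8,8'-binaphthalene, via bis(isopropyl ketone) 16 (not isolated)
Conditions: TsOH·H2O (0.5 equiv), toluene, reflux, Dean–Stark trap
Reagents that add atoms: none
Why: Pinacol rearrangement followed by aromatic cyclodehydration (intramolecular Friedel–Crafts hydroxyalkylation, then dehydration): ionisation of the tertiary hydroxyl and a 1,2-hydride shift from C4 give the isopropyl ketone, C4a (para to the methoxy group) attacks the protonated carbonyl through a six-membered transition state, and loss of water leaves the conjugated C3=C4 alkene without touching C1.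

**Step 10**
Reactants: 17 (aS,1S,1'S)-4,4'-diisopropyl-7,7'-dimethoxy-1,1',6,6'-tetramethyl-1,1',2,2'-tetrahydro-8,8'-binaphthalene
Product: 18 (aS,1S,1'S,4S,4'S)-4,4'-diisopropyl-7,7'-dimethoxy-1,1',6,6'-tetramethyl-1,1',2,2',3,3',4,4'-octahydro-8,8'-binaphthalene
Conditions: H2 (4 atm), 10% Pd/C, EtOAc, rt
Reagents that add atoms: none
Why: Substrate-controlled heterogeneous hydrogenation: peri strain with the C8 aryl group holds each C1 methyl pseudoaxial over one face of the half-chair, hydrogen should be delivered to C3=C4 from the opposite face, and the isopropyl group then ends cis to the methyl (4S from 1S), the facial bias expected from hydrogenation of 4-isopropyl-1-methyl-1,2-dihydronaphthalenes to cis-calamenenes.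

**Step 11**
Reactants: 18 (aS,1S,1'S,4S,4'S)-4,4'-diisopropyl-7,7'-dimethoxy-1,1',6,6'-tetramethyl-1,1',2,2',3,3',4,4'-octahydro-8,8'-binaphthalene
Product: 19 (aS,1S,1'S,4S,4'S)-4,4'-diisopropyl-1,1',6,6'-tetramethyl-1,1',2,2',3,3',4,4'-octahydro-8,8'-binaphthalene-7,7'-diol (CNP0152871.1)
Conditions: BBr3 (6 equiv), CH2Cl2, −78 °C to rt; H2O
Reagents that add atoms: none
Why: Lewis-acid ether cleavage: BBr3 coordinates the twisted, di-ortho-substituted methoxy oxygens and bromide removes the methyl groups, leaving the benzylic stereocentres and the axis untouched.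

**Compound list**
1 | 5-bromo-2-methylanisole | COc1cc(Br)ccc1C | starting material
2 | (6-bromo-2-methoxy-3-methylphenyl)lithium (formed in the flask) | COc1c(C)ccc(Br)c1[Li] | intermediate
3 | 1-bromo-2-iodo-3-methoxy-4-methylbenzene | COc1c(C)ccc(Br)c1I | intermediate
4 | rac-6,6'-dibromo-2,2'-dimethoxy-3,3'-dimethylbiphenyl | COc1c(C)ccc(Br)c1-c1c(OC)c(C)ccc1Br | intermediate
5 | (aS)-6,6'-dibromo-2,2'-dimethoxy-3,3'-dimethylbiphenyl (P helicity: seen along the aryl–aryl bond, the rear C–Br carbon lies 90° clockwise from the front C–Br carbon; the same twist, then defined by the two C–O carbons, is kept in all later compounds) | COc1c(C)ccc(Br)c1-c1c(OC)c(C)ccc1Br | intermediate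
6 | trimethyl borate | COB(OC)OC | starting material
7 | (aS)-(2,2'-dimethoxy-3,3'-dimethylbiphenyl-6,6'-diyl)dilithium (formed in the flask) | COc1c(C)ccc([Li])c1-c1c(OC)c(C)ccc1[Li] | intermediate
8 | (aS)-tetramethyl (2,2'-dimethoxy-3,3'-dimethylbiphenyl-6,6'-diyl)diboronate (formed in the flask) | COc1c(C)ccc(B(OC)OC)c1-c1c(OC)c(C)ccc1B(OC)OC | intermediate
9 | (aS)-(2,2'-dimethoxy-3,3'-dimethylbiphenyl-6,6'-diyl)diboronic acid | COc1c(C)ccc(B(O)O)c1-c1c(OC)c(C)ccc1B(O)O | intermediate
10 | ethyl sorbate, ethyl (2E,4E)-hexa-2,4-dienoate | C/C=C/C=C/C(=O)OCC | starting material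
11 | diethyl (3Z,3'Z,5S,5'S)-5,5'-[(aS)-2,2'-dimethoxy-3,3'-dimethylbiphenyl-6,6'-diyl]bis(hex-3-enoate) | COc1c(C)ccc([C@@H](C)/C=C\CC(=O)OCC)c1-c1c(OC)c(C)ccc1[C@@H](C)/C=C\CC(=O)OCC | intermediate
12 | diethyl (5S,5'S)-5,5'-[(aS)-2,2'-dimethoxy-3,3'-dimethylbiphenyl-6,6'-diyl]dihexanoate | COc1c(C)ccc([C@@H](C)CCCC(=O)OCC)c1-c1c(OC)c(C)ccc1[C@@H](C)CCCC(=O)OCC | intermediate
13 | dipotassium bis-enolate of 12 (formed in the flask) | COc1c(C)ccc([C@@H](C)CCC=C(O[K])OCC)c1-c1c(OC)c(C)ccc1[C@@H](C)CCC=C(O[K])OCC | intermediate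
14 | diethyl (5S,5'S)-5,5'-[(aS)-2,2'-dimethoxy-3,3'-dimethylbiphenyl-6,6'-diyl]bis(2-hydroxyhexanoate), both C2 epimers | COc1c(C)ccc([C@@H](C)CCC(O)C(=O)OCC)c1-c1c(OC)c(C)ccc1[C@@H](C)CCC(O)C(=O)OCC | intermediate
15 | (6S,6'S)-6,6'-[(aS)-2,2'-dimethoxy-3,3'-dimethylbiphenyl-6,6'-diyl]bis(2-methylheptane-2,3-diol), both C3 epimers | COc1c(C)ccc([C@@H](C)CCC(O)C(C)(C)O)c1-c1c(OC)c(C)ccc1[C@@H](C)CCC(O)C(C)(C)O | intermediate
16 | (6S,6'S)-6,6'-[(aS)-2,2'-dimethoxy-3,3'-dimethylbiphenyl-6,6'-diyl]bis(2-methylheptan-3-one) (formed in the flask) | COc1c(C)ccc([C@@H](C)CCC(=O)C(C)C)c1-c1c(OC)c(C)ccc1[C@@H](C)CCC(=O)C(C)C | intermediate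
17 | (aS,1S,1'S)-4,4'-diisopropyl-7,7'-dimethoxy-1,1',6,6'-tetramethyl-1,1',2,2'-tetrahydro-8,8'-binaphthalene (tetralin numbering of the plan; C3=C4 alkenes) | Cc1cc2c(c(-c3c(OC)c(C)cc4c3[C@@H](C)CC=C4C(C)C)c1OC)[C@@H](C)CC=C2C(C)C | intermediate
18 | (aS,1S,1'S,4S,4'S)-4,4'-diisopropyl-7,7'-dimethoxy-1,1',6,6'-tetramethyl-1,1',2,2',3,3',4,4'-octahydro-8,8'-binaphthalene (1,4-cis in each half) | Cc1cc2c(c(-c3c(OC)c(C)cc4c3[C@@H](C)CC[C@H]4C(C)C)c1OC)[C@@H](C)CC[C@H]2C(C)C | intermediate
19 | (aS,1S,1'S,4S,4'S)-4,4'-diisopropyl-1,1',6,6'-tetramethyl-1,1',2,2',3,3',4,4'-octahydro-8,8'-binaphthalene-7,7'-diol, the 8,8'-dimer of cis-7-hydroxycalamenene | Cc1cc2c(c(-c3c(O)c(C)cc4c3[C@@H](C)CC[C@H]4C(C)C)c1O)[C@@H](C)CC[C@H]2C(C)C | target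

**Step count**
Total steps: 11. Longest linear sequence: 11 steps, from 5-bromo-2-methylanisole (1).

**Steps most likely to fail**

Step 5. Transmetalation from the ortho-aryl-substituted boron to iridium may be slower than protodeboronation, the second arylation may stall after the first, or the axis may be mismatched with the ligand and erode face selection at C1. Fallback, from 9 to 12: rhodium-catalysed asymmetric 1,4-addition of 9 to ethyl (E)-crotonate ([Rh(acac)(C2H4)2] with the binap enantiomer that gives 3S, dioxane/H2O, 100 °C) should give diethyl (3S,3'S)-3,3'-[(aS)-2,2'-dimethoxy-3,3'-dimethylbiphenyl-6,6'-diyl]dibutanoate F1. Reduction with DIBAL-H (CH2Cl2, −78 °C) gives the dialdehyde (3S,3'S)-3,3'-[(aS)-2,2'-dimethoxy-3,3'-dimethylbiphenyl-6,6'-diyl]dibutanal F2. Horner–Wadsworth–Emmons olefination (triethyl phosphonoacetate, NaH, THF) gives diethyl (2E,2'E,5S,5'S)-5,5'-[(aS)-2,2'-dimethoxy-3,3'-dimethylbiphenyl-6,6'-diyl]bis(hex-2-enoate) F3. Hydrogenation (H2, Pd/C, EtOAc) then rejoins the route at 12.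

Step 9. The tertiary cation may be captured by C4a before the hydride shift (seven-membered ring), an alkyl shift may compete with the hydride shift, or the electron-rich styrene product may oligomerise in acid. Fallback, from 12 to 17: bromination para to each methoxy group (NBS, MeCN, 0 °C) should give diethyl (5S,5'S)-5,5'-[(aS)-5,5'-dibromo-2,2'-dimethoxy-3,3'-dimethylbiphenyl-6,6'-diyl]dihexanoate F4. Intramolecular palladium-catalysed α-arylation of the ester enolates (Pd(OAc)2, P(t-Bu)3, LiHMDS, toluene, 60 °C) closes C4–C4a and C4'–C4a' to diethyl (aS,1S,1'S)-7,7'-dimethoxy-1,1',6,6'-tetramethyl-1,1',2,2',3,3',4,4'-octahydro-8,8'-binaphthalene-4,4'-dicarboxylate F5 (C4 epimers). Excess MeMgBr (THF) gives the bis(tertiary alcohol) 2,2'-[(aS,1S,1'S)-7,7'-dimethoxy-1,1',6,6'-tetramethyl-1,1',2,2',3,3',4,4'-octahydro-8,8'-binaphthalene-4,4'-diyl]di(propan-2-ol) F6. Dehydration with equilibration to the endocyclic alkene (TsOH, toluene, reflux) rejoins the route at 17.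

Step 10. Facial discrimination on the metal surface may be poor at one or both alkenes, giving trans units, or reduction of the hindered isopropyl-bearing alkene may be sluggish. Fallback, from 17 to 18: catalyst-controlled homogeneous hydrogenation with a cationic iridium complex of a chiral phosphinooxazoline, [Ir(cod)(t-Bu-PHOX)]BArF (BArF = B[3,5-(CF3)2C6H3]4; H2 50 bar, CH2Cl2, rt). The ligand enantiomer is chosen so that reagent control reinforces delivery of hydrogen anti to the C1 methyl. This leads directly to 18 with no new compound.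

**Further compounds**
F1 | step 5 | diethyl (3S,3'S)-3,3'-[(aS)-2,2'-dimethoxy-3,3'-dimethylbiphenyl-6,6'-diyl]dibutanoate | COc1c(C)ccc([C@@H](C)CC(=O)OCC)c1-c1c(OC)c(C)ccc1[C@@H](C)CC(=O)OCC
F2 | step 5 | (3S,3'S)-3,3'-[(aS)-2,2'-dimethoxy-3,3'-dimethylbiphenyl-6,6'-diyl]dibutanal | COc1c(C)ccc([C@@H](C)CC=O)c1-c1c(OC)c(C)ccc1[C@@H](C)CC=O
F3 | step 5 | diethyl (2E,2'E,5S,5'S)-5,5'-[(aS)-2,2'-dimethoxy-3,3'-dimethylbiphenyl-6,6'-diyl]bis(hex-2-enoate) | COc1c(C)ccc([C@@H](C)C/C=C/C(=O)OCC)c1-c1c(OC)c(C)ccc1[C@@H](C)C/C=C/C(=O)OCC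
F4 | step 9 | diethyl (5S,5'S)-5,5'-[(aS)-5,5'-dibromo-2,2'-dimethoxy-3,3'-dimethylbiphenyl-6,6'-diyl]dihexanoate | COc1c(C)cc(Br)c([C@@H](C)CCCC(=O)OCC)c1-c1c(OC)c(C)cc(Br)c1[C@@H](C)CCCC(=O)OCC
F5 | step 9 | diethyl (aS,1S,1'S)-7,7'-dimethoxy-1,1',6,6'-tetramethyl-1,1',2,2',3,3',4,4'-octahydro-8,8'-binaphthalene-4,4'-dicarboxylate (C4 epimers) | Cc1cc2c(c(-c3c(OC)c(C)cc4c3[C@@H](C)CCC4C(=O)OCC)c1OC)[C@@H](C)CCC2C(=O)OCC
F6 | step 9 | 2,2'-[(aS,1S,1'S)-7,7'-dimethoxy-1,1',6,6'-tetramethyl-1,1',2,2',3,3',4,4'-octahydro-8,8'-binaphthalene-4,4'-diyl]di(propan-2-ol) (C4 epimers) | Cc1cc2c(c(-c3c(OC)c(C)cc4c3[C@@H](C)CCC4C(C)(C)O)c1OC)[C@@H](C)CCC2C(C)(C)O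
F0 | step 10 | none | none
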